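Take logarithms of the unconverted fraction first, because that is how a time constant is read from a curve.

| flask | starting material | partner | free catalyst | time |
|---|---|---|---|---|
| eta | 300 mM | 900 mM | 6.00 mM |  |
| gamma | 180 mM | 780 mM | 6.00 mM |  |
| beta | 300 mM | 2700 mM | 6.00 mM |  |
| epsilon | 300 mM | 900 mM | 18.0 mM |  |
| delta | 600 mM | 1800 mM | 6.00 mM | 10 h |

| run | time / h | [target] / mM |
|---|---|---|
| eta run | 1.2 | 42.5 |
| eta run | 2.5 | 76.5 |
| eta run | 3.8 | 102.8 |
| eta run | 5.0 | 119.8 |
| eta run | 6.2 | 131.9 |
| eta run | 7.5 | 136.8 |
| eta run | 8.8 | 148.0 |
| eta run | 10 | 154.0 |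
| gamma run | 1.2 | 22.3 |
| gamma run | 2.5 | 39.7 |
| gamma run | 3.8 | 55.3 |
| gamma run | 5.0 | 62.0 |
| gamma run | 6.2 | 72.8 |
| gamma run | 7.5 | 78.3 |
| gamma run | 8.8 | 87.8 |
| gamma run | 10 | 87.5 |
| beta run | 1.2 | 105.5 |
| beta run | 2.5 | 157.1 |
| beta run | 3.8 | 177.0 |
| beta run | 5.0 | 178.1 |
| beta run | 6.2 | 170.1 |
| beta run | 7.5 | 155.9 |
| beta run | 8.8 | 141.2 |
| beta run | 10 | 128.6 |
| epsilon run | 1.2 | 111.8 |
| epsilon run | 2.5 | 170.6 |
| epsilon run | 3.8 | 198.7 |
| epsilon run | 5.0 | 212.2 |
| epsilon run | 6.2 | 213.8 |
| epsilon run | 7.5 | 214.5 |
| epsilon run | 8.8 | 205.1 |
| epsilon run | 10 | 204.2 |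

(scatter of a reading: 2 mM)

- apparent order in [free catalyst] of the starting rate, round the charge of the eta run (the rate where two percent of its starting material have turned into target)
- apparent order in [partner] of the starting rate, round the charge of the eta run (the rate where two percent of its starting material have turned into target)
- target in the delta run at 10 h, as a share of the starting material charged

- Overall: starting material + partner -> target, with free catalyst as catalyst.
- Constant volume, constant temperature.
- An order is taken over about fifteen percent of the charge, up and down.

While partner stands in excess, starting material decays almost exponentially (pseudo-first-order), so I read one constant from the first reading of eta, of beta and of epsilon, ln([starting material]₀/([starting material]₀ − [target]))/t. I get 0.127 h⁻¹ for eta, 0.361 h⁻¹ for beta and 0.389 h⁻¹ for epsilon. Orders are then ratios of logarithms: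

order in [partner] ≈ ln(beta/eta) / ln(charge ratio) = 0.949

order in [free catalyst] ≈ ln(epsilon/eta) / ln(charge ratio) = 1.02

For delta I bracket the share. From above, I let no target be lost. Delta has twice eta's partner and the same free catalyst, so I scale eta's constant with partner; the main step keeps the excess of partner over starting material constant, so delta's unconverted fraction s at the asked time is

s = 0.130

and the ceiling is 87.0%.

But beta falls from 178.1 mM to 128.6 mM, so target is lost. I call the loss ratio σ the pace of target's loss per target over the pace of formation per starting material, and I assume partner multiplies both, so that it cancels. At a peak, formation equals loss, so σ = [starting material]/[target] there. Beta's readings peak between 3.8 h and 5.0 h, which gives a reading of σ = 0.344. Then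

share = (s^σ − s)/(1 − σ), peak share = σ^(σ/(1 − σ)) = 57.2%

This tightens the ceiling, as far as σ carries over from beta to delta. At delta's s the rule gives 55.8%, which is my estimate. The floor is eta's last reading, 51.3%, from the same proportions and free catalyst with half delta's partner. Delta's s is smaller than the s of the rule's peak, so delta has passed that peak, yet my estimate is higher than eta's reading.

The forecast says 1 and 1, with “both orders are near 1”, and 56% (47% to 63%).

The flask gives orders of 1.1 in [free catalyst] and 1.0 in [partner], and a share of 54.1%, which is lower than the tightened ceiling and higher than the floor.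

    2 free catalyst ⇌ catalyst dimer, settled at all times (2520 L mol⁻¹)
    catalyst dimer + starting material + partner → target + catalyst dimer (59.76 L² mol⁻² h⁻¹)
    target + partner → side product (0.03708 L mol⁻¹ h⁻¹)
    target → decomposed product (0.02293 h⁻¹)

On epsilon, if the loss keeps its pace while formation runs 3.06 times faster, σ becomes 0.113 and the peak share 75.7%, against a reading of 71.5%. In delta, target meets partner and goes to side product: the run without that loss reaches 75.4% instead of 54.1%, a gain of 21 percentage points.

The numbers in the tables are simulated from invented constants, and the scatter is random.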